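**Plan**

- Late-stage cuts: the 7-OH is masked as a silyl ether, the (E)-hydroxymethylbutenyl chain is cut at its aryl–vinyl bond back to an aryl bromide, the prenyl group is cut back to an allyl group, and the C4 ketone is traced to a C4 methyl ether.
- Enabling feature: ring C is an oxygen heterocycle fused to phenolic ring A (O1 on C8a, C4 on C4a) and carries ring B on C2. Cutting O1–C2 and C3–C4 therefore gives a methoxy ortho-quinone methide of ring A and a ring B styrene.
- Forward order: the ring B styrene is made from 3-bromo-4-hydroxybenzaldehyde and the ring A acetal from 2,4-dihydroxybenzaldehyde. The two are joined in the [4+2] reaction that closes ring C, followed by C4 oxidation, cross-metathesis, Heck coupling and desilylation.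
- Stereochemistry: C2 (S), the only stereocentre of the target, is set in the cycloaddition by a confined chiral Brønsted acid. C4 is stereogenic only transiently, and the E alkene comes from the Heck reaction.

Key step: step 7

The enantiomer of the chiral acid that delivers the 2S chroman is used in step 7.

**Route**

Step 1
Reactants: 1 3-bromo-4-hydroxybenzaldehyde; 2 allyl bromide
Product: 3 4-(allyloxy)-3-bromobenzaldehyde
Conditions: K2CO3, DMF, rt
Reagents that add atoms: none
Why: Williamson O-alkylation of an acidic phenol (para-formyl, ortho-bromo) with a reactive allylic halide should be clean.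

Step 2
Reactants: 3 4-(allyloxy)-3-bromobenzaldehyde
Product: 5 3-allyl-5-bromo-4-hydroxybenzaldehyde, via dienone 4 (not isolated)
Conditions: N,N-diethylaniline, 190 °C
Reagents that add atoms: none
Why: the aromatic Claisen rearrangement ([3,3]-sigmatropic shift) can deliver the allyl group only to the single free ortho position, and dienone 4 then tautomerises to the phenol.

Step 3
Reactants: 5 3-allyl-5-bromo-4-hydroxybenzaldehyde
Product: 6 3-allyl-5-bromo-4-methoxybenzaldehyde
Conditions: MeI, K2CO3, DMF, rt
Reagents that add atoms: iodomethane, CI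
Why: O-methylation of the phenoxide (Williamson ether synthesis) should proceed despite the two ortho substituents because the phenol is acidic and the electrophile is small.

Step 4
Reactants: 6 3-allyl-5-bromo-4-methoxybenzaldehyde
Product: 7 1-allyl-3-bromo-2-methoxy-5-vinylbenzene
Conditions: Ph3PCH3Br, KOtBu, THF, 0 °C to rt
Reagents that add atoms: methyltriphenylphosphonium bromide, C[P+](c1ccccc1)(c1ccccc1)c1ccccc1.[Br-]
Why: Wittig methylenation of an aromatic aldehyde with the unstabilised ylide is reliable, and the aryl bromide and allyl group are inert to it.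

Step 5
Reactants: 8 2,4-dihydroxybenzaldehyde
Product: 9 2-hydroxy-4-(triisopropylsilyloxy)benzaldehyde
Conditions: TIPSCl, imidazole, CH2Cl2, 0 °C
Reagents that add atoms: triisopropylsilyl chloride, CC(C)[Si](Cl)(C(C)C)C(C)C
Why: silylation should take place only at the 4-hydroxyl because the 2-hydroxyl is tied up in a hydrogen bond to the formyl group, and the triisopropylsilyl ether is chosen to withstand the later acid and amine-base steps.

Step 6
Reactants: 9 2-hydroxy-4-(triisopropylsilyloxy)benzaldehyde
Product: 10 2-(dimethoxymethyl)-5-(triisopropylsilyloxy)phenol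
Conditions: HC(OMe)3, PPTS (cat.), MeOH, rt; then Et3N, filtration through basic alumina
Reagents that add atoms: trimethyl orthoformate, COC(OC)OC (the solvent methanol, CO, exchanges with it)
Why: acid-catalysed acetalisation with the orthoformate as dehydrating methoxy donor is standard for salicylaldehydes, and the basic quench keeps the labile phenolic acetal from losing methanol before use.

Step 7
Reactants: 10 2-(dimethoxymethyl)-5-(triisopropylsilyloxy)phenol; 7 1-allyl-3-bromo-2-methoxy-5-vinylbenzene
Product: 12 (2S,4S)-2-(3-allyl-5-bromo-4-methoxyphenyl)-4-methoxy-7-(triisopropylsilyloxy)chroman, via ortho-quinone methide 11 (not isolated)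
Conditions: imidodiphosphorimidate acid (N-triflyl, built from two 3,3'-bis[3,5-bis(trifluoromethyl)phenyl]-BINOL units; 5 mol%, one enantiomer), 5 Å molecular sieves, CHCl3, −40 °C
Reagents that add atoms: none
Why: Proposed new method: the strong chiral acid protonates one acetal oxygen of 10 and methanol leaves, giving an oxocarbenium ion whose neutral form is the (E)-methoxy ortho-quinone methide 11, kept as a hydrogen-bonded ion pair inside the chiral anion; the CH2 terminus of styrene 7 adds to the methide carbon (C3–C4) while the ring A oxygen closes onto the developing ring B benzylic cation (O1–C2), an asynchronous inverse-demand hetero-Diels–Alder reaction that re-aromatises ring A. The closest known reactions are chiral phosphoric acid catalysed [4+2] cycloadditions of ortho-quinone methides with styrenes and achiral acid-mediated chroman formation from salicylaldehyde acetals and alkenes; what is new is their combination under a confined imidodiphosphorimidate acid. Ring C is closed by intermolecular [4+2] annulation, four atoms (O1, C8a, C4a, C4) coming from 11 and two (C2, C3) from 7. C2 is set by the chiral counter-anion, which leaves one face of the bound methide open and so fixes the enantiotopic face of the styrene that is attacked, and C4 follows from the endo approach of ring B to the (E)-methide (2,4-cis); the C4 configuration is of no consequence because that carbon later becomes the carbonyl. Regioselectivity rests on polarity (nucleophilic alkene terminus to electrophilic methide carbon, cation at the carbon that ring B stabilises), chemoselectivity for the vinyl over the allyl group on the inability of the unconjugated monosubstituted alkene to stabilise a cation, and the 7-silyloxy group para to the methide carbon eases ionisation; low temperature and sieves that take up methanol guard against re-ionisation at C4 or C2 and against oligomerisation of 7.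

Step 8
Reactants: 12 (2S,4S)-2-(3-allyl-5-bromo-4-methoxyphenyl)-4-methoxy-7-(triisopropylsilyloxy)chroman
Product: 14 (S)-2-(3-allyl-5-bromo-4-methoxyphenyl)-7-(triisopropylsilyloxy)chroman-4-one, via hemiketal 13 (not isolated)
Conditions: DDQ (1.3 equiv), CH2Cl2/pH 7 phosphate buffer (10:1), 0 °C
Reagents that add atoms: water, O
Why: DDQ should abstract hydride from the pseudo-axial C4–H, which is benzylic to the 2,4-dioxygenated ring A and alpha to the methoxy group, and water traps the oxocarbenium ion as hemiketal 13, which loses methanol; this is the reaction type of the oxidative cleavage of dialkoxybenzyl ethers by DDQ, and C2 stays untouched because a cation there would be far less stabilised.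

Step 9
Reactants: 14 (S)-2-(3-allyl-5-bromo-4-methoxyphenyl)-7-(triisopropylsilyloxy)chroman-4-one
Product: 15 (S)-2-[3-bromo-4-methoxy-5-(3-methylbut-2-enyl)phenyl]-7-(triisopropylsilyloxy)chroman-4-one
Conditions: second-generation Grubbs catalyst RuCl2(=CHPh)(H2IMes)(PCy3) (5 mol%), 2-methylbut-2-ene/CH2Cl2, 35 °C
Reagents that add atoms: 2-methylbut-2-ene, CC=C(C)C
Why: olefin cross-metathesis of a terminal allylarene with excess 2-methylbut-2-ene is the standard way to a prenylarene, is driven by loss of propene, and runs under neutral conditions that leave the ketone, the aryl bromide, the silyl ether and C2 alone.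

Step 10
Reactants: 15 (S)-2-[3-bromo-4-methoxy-5-(3-methylbut-2-enyl)phenyl]-7-(triisopropylsilyloxy)chroman-4-one; 16 2-methylbut-3-en-2-ol
Product: 17 (S)-2-{3-[(E)-3-hydroxy-3-methylbut-1-enyl]-4-methoxy-5-(3-methylbut-2-enyl)phenyl}-7-(triisopropylsilyloxy)chroman-4-one
Conditions: Pd(P(t-Bu)3)2 (5 mol%), Cy2NMe, 1,4-dioxane, 70 °C
Reagents that add atoms: none
Why: in this Mizoroki–Heck reaction the aryl group adds to the terminal alkene carbon and syn beta-hydride elimination can occur only toward the benzylic carbon (the carbinol carbon has no hydrogen), giving the E alkene, while the trisubstituted prenyl alkene does not insert and the hindered amine at moderate temperature should spare the base-sensitive C2 centre.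

Step 11
Reactants: 17 (S)-2-{3-[(E)-3-hydroxy-3-methylbut-1-enyl]-4-methoxy-5-(3-methylbut-2-enyl)phenyl}-7-(triisopropylsilyloxy)chroman-4-one
Product: 18 (S)-7-hydroxy-2-{3-[(E)-3-hydroxy-3-methylbut-1-enyl]-4-methoxy-5-(3-methylbut-2-enyl)phenyl}chroman-4-one (CNP0222710.1)
Conditions: TBAF, AcOH (1:1), THF, 0 °C
Reagents that add atoms: none
Why: fluoride-mediated desilylation of an aryl silyl ether para to a carbonyl group is fast, and the acetic acid buffer prevents base-induced opening of ring C (which would racemise C2) without being acidic enough to ionise the tertiary allylic alcohol.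

**Compound list**

1 | 3-bromo-4-hydroxybenzaldehyde | O=Cc1ccc(O)c(Br)c1 | starting material
2 | allyl bromide | C=CCBr | starting material
3 | 4-(allyloxy)-3-bromobenzaldehyde | O=Cc1ccc(OCC=C)c(Br)c1 | intermediate
4 | 6-allyl-2-bromo-4-formylcyclohexa-2,4-dien-1-one (racemic, formed in the flask) | O=CC1=CC(CC=C)C(=O)C(Br)=C1 | intermediate
5 | 3-allyl-5-bromo-4-hydroxybenzaldehyde | O=Cc1cc(CC=C)c(O)c(Br)c1 | intermediate
6 | 3-allyl-5-bromo-4-methoxybenzaldehyde | O=Cc1cc(CC=C)c(OC)c(Br)c1 | intermediate
7 | 1-allyl-3-bromo-2-methoxy-5-vinylbenzene | C=CCc1cc(C=C)cc(Br)c1OC | intermediate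
8 | 2,4-dihydroxybenzaldehyde | O=Cc1ccc(O)cc1O | starting material
9 | 2-hydroxy-4-(triisopropylsilyloxy)benzaldehyde | O=Cc1ccc(O[Si](C(C)C)(C(C)C)C(C)C)cc1O | intermediate
10 | 2-(dimethoxymethyl)-5-(triisopropylsilyloxy)phenol | COC(OC)c1ccc(O[Si](C(C)C)(C(C)C)C(C)C)cc1O | intermediate
11 | (E)-6-(methoxymethylidene)-3-(triisopropylsilyloxy)cyclohexa-2,4-dien-1-one (ortho-quinone methide, formed in the flask) | CO/C=C1\C=CC(O[Si](C(C)C)(C(C)C)C(C)C)=CC1=O | intermediate
12 | (2S,4S)-2-(3-allyl-5-bromo-4-methoxyphenyl)-4-methoxy-7-(triisopropylsilyloxy)chroman (2,4-cis) | C=CCc1cc([C@@H]2C[C@H](OC)c3ccc(O[Si](C(C)C)(C(C)C)C(C)C)cc3O2)cc(Br)c1OC | intermediate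
13 | (2S)-2-(3-allyl-5-bromo-4-methoxyphenyl)-4-methoxy-7-(triisopropylsilyloxy)chroman-4-ol (hemiketal, C4 unassigned, formed in the flask) | C=CCc1cc([C@@H]2CC(O)(OC)c3ccc(O[Si](C(C)C)(C(C)C)C(C)C)cc3O2)cc(Br)c1OC | intermediate
14 | (S)-2-(3-allyl-5-bromo-4-methoxyphenyl)-7-(triisopropylsilyloxy)chroman-4-one | C=CCc1cc([C@@H]2CC(=O)c3ccc(O[Si](C(C)C)(C(C)C)C(C)C)cc3O2)cc(Br)c1OC | intermediate
15 | (S)-2-[3-bromo-4-methoxy-5-(3-methylbut-2-enyl)phenyl]-7-(triisopropylsilyloxy)chroman-4-one | CC(C)=CCc1cc([C@@H]2CC(=O)c3ccc(O[Si](C(C)C)(C(C)C)C(C)C)cc3O2)cc(Br)c1OC | intermediate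
16 | 2-methylbut-3-en-2-ol | C=CC(C)(C)O | starting material
17 | (S)-2-{3-[(E)-3-hydroxy-3-methylbut-1-enyl]-4-methoxy-5-(3-methylbut-2-enyl)phenyl}-7-(triisopropylsilyloxy)chroman-4-one | COc1c(/C=C/C(C)(C)O)cc([C@@H]2CC(=O)c3ccc(O[Si](C(C)C)(C(C)C)C(C)C)cc3O2)cc1CC=C(C)C | intermediate
18 | (S)-7-hydroxy-2-{3-[(E)-3-hydroxy-3-methylbut-1-enyl]-4-methoxy-5-(3-methylbut-2-enyl)phenyl}chroman-4-one (CNP0222710.1) | COc1c(/C=C/C(C)(C)O)cc([C@@H]2CC(=O)c3ccc(O)cc3O2)cc1CC=C(C)C | target

**Step count**

Total: 11 steps. Longest linear sequence: 9 steps (steps 1–4, then 7–11); the ring A branch (steps 5 and 6) joins at step 7.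

**Steps most likely to fail**

Step 7. The acid may give poor facial discrimination at C2. The product may also re-ionise at C4 or C2 under the acid, which would erode the enantiomeric purity or lead to loss of methanol, and the styrene may oligomerise cationically. The fallback sets out from 10 and 7 and uses the known achiral version of the reaction: Sc(OTf)3 (5 mol%) in CH2Cl2 at −20 °C should give the racemic 2,4-cis-2-(3-allyl-5-bromo-4-methoxyphenyl)-4-methoxy-7-(triisopropylsilyloxy)chroman F1. Preparative chromatography on a chiral stationary phase then separates the wanted enantiomer from the (2R,4R)-enantiomer F2, which is discarded. The route is rejoined at 12.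

Step 8. Hydride abstraction may occur at the doubly activated allyl CH2 or at C2 in competition with C4, or the oxidation may run on toward the flavone level. The fallback sets out from 12 and splits the oxidation into solvolysis and alcohol oxidation. Mild acid in aqueous THF (PPTS, 40 °C) should exchange the ionisable benzylic methoxy group for hydroxyl, giving the (2S)-2-(3-allyl-5-bromo-4-methoxyphenyl)-7-(triisopropylsilyloxy)chroman-4-ol F3 as a mixture of C4 epimers. Dess–Martin periodinane (NaHCO3, CH2Cl2, 0 °C) then oxidises both epimers to the same ketone. The route is rejoined at 14.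

Step 10. The amine base at elevated temperature may open ring C through the enolate (retro-oxa-Michael) and re-close it, racemising C2, and oxidative addition into the ortho-methoxy aryl bromide may be slow enough to make this competitive. The fallback sets out from 15 and replaces the base-mediated coupling by a base-free Stille coupling. Hydrostannation of 2-methylbut-3-yn-2-ol with Bu3SnH and PdCl2(PPh3)2 gives (E)-2-methyl-4-(tributylstannyl)but-3-en-2-ol F4, which is coupled with 15 using Pd(PPh3)4 in toluene at 90 °C with retention of the E geometry. The route is rejoined at 17.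

**Further compounds**

F1 | step 7 | racemic 2,4-cis-2-(3-allyl-5-bromo-4-methoxyphenyl)-4-methoxy-7-(triisopropylsilyloxy)chroman (both enantiomers) | C=CCc1cc([C@@H]2C[C@H](OC)c3ccc(O[Si](C(C)C)(C(C)C)C(C)C)cc3O2)cc(Br)c1OC.C=CCc1cc([C@H]2C[C@@H](OC)c3ccc(O[Si](C(C)C)(C(C)C)C(C)C)cc3O2)cc(Br)c1OC
F2 | step 7 | (2R,4R)-2-(3-allyl-5-bromo-4-methoxyphenyl)-4-methoxy-7-(triisopropylsilyloxy)chroman | C=CCc1cc([C@H]2C[C@@H](OC)c3ccc(O[Si](C(C)C)(C(C)C)C(C)C)cc3O2)cc(Br)c1OC
F3 | step 8 | (2S)-2-(3-allyl-5-bromo-4-methoxyphenyl)-7-(triisopropylsilyloxy)chroman-4-ol (C4 epimers) | C=CCc1cc([C@@H]2CC(O)c3ccc(O[Si](C(C)C)(C(C)C)C(C)C)cc3O2)cc(Br)c1OC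
F4 | step 10 | (E)-2-methyl-4-(tributylstannyl)but-3-en-2-ol | CCCC[Sn](CCCC)(CCCC)/C=C/C(C)(C)O
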